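**Strategy.** Ring atoms are numbered C1 (CMe2), C2 (CHBr), C3 (alkylidene), C4 (CHCl), C5, C6 (CHCl), the side chain C7 and C8. Everything rests on disconnecting C1–C2, because quaternary C1 sits between chlorinated C6 and brominated C2 of the cyclohexane ring. In one operation a Cl+-induced cation–olefin cyclisation forms this bond, closes the six-membered ring, sets C2 and C6 relative to the C4 silyloxy group and ends, by loss of silicon from C7, as the exocyclic C3=C7=C8 allene. Its precursor is the TBDPS ether of (1Z)-1-bromo-2-[(1R)-1-hydroxy-4-methylpent-3-enyl]-3-(triethylsilyl)buta-1,3-diene. Chloride inversion at C4, allene hydroboration–oxidation and bromination finish the target.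

Key step: step 9

Remark on the precursor: the C4 oxygen carries tert-butyldiphenylsilyl (TBDPS), not a smaller silyl group. A bulkier, less basic ether oxygen is less able to open the chloriranium ion at C1 to a five-membered chloroether, and it withstands AcOH (step 6) and SbCl5 (step 9).

Assumption: Ru[(R,R)-TsDPEN](p-cymene) is taken to give the (R)-carbinol from the ynone, the alkyne playing the part of the aryl group of an aryl ketone; the enantiomeric catalyst would be used if the sense proved opposite.

The labels C1–C8 are also used for the corresponding carbons of the acyclic intermediates.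

Step 1
Reactants: 1 4-methylpent-3-enoic acid
Product: 3 N-methoxy-N,4-dimethylpent-3-enamide, via acyl imidazolide 2 (not isolated)
Conditions: CDI, CH2Cl2, 0 °C → rt; then MeNHOMe·HCl, rt
Reagents that add atoms: N,O-dimethylhydroxylamine hydrochloride, CNOC.Cl
Why: Weinreb amide formation through the acyl imidazolide is a standard amidation whose near-neutral conditions should leave the β,γ-alkene out of conjugation.

Step 2
Reactants: 3 N-methoxy-N,4-dimethylpent-3-enamide; 4 ethynyltrimethylsilane
Product: 6 6-methyl-1-(trimethylsilyl)hept-5-en-1-yn-3-one, via lithium acetylide 5 (not isolated)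
Conditions: 4, n-BuLi, THF, −78 °C; then 3, −78 → −20 °C; cold aq. NH4Cl
Reagents that add atoms: none
Why: Weinreb ketone synthesis, in which the N-methoxy chelate survives until the cold quench, so the acetylide should add only once and the skipped enone should not move into conjugation.

Step 3
Reactants: 6 6-methyl-1-(trimethylsilyl)hept-5-en-1-yn-3-one
Product: 7 (3R)-6-methyl-1-(trimethylsilyl)hept-5-en-1-yn-3-ol
Conditions: Ru[(R,R)-TsDPEN](p-cymene) (1 mol %), i-PrOH, rt
Reagents that add atoms: none
Why: Noyori asymmetric transfer hydrogenation of an ynone under base-free conditions, the chiral catalyst delivering hydride to the carbonyl face that gives the (R)-carbinol at C4 while alkyne and alkene stay untouched.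

Step 4
Reactants: 7 (3R)-6-methyl-1-(trimethylsilyl)hept-5-en-1-yn-3-ol
Product: 8 tert-butyl{[(3R)-6-methyl-1-(trimethylsilyl)hept-5-en-1-yn-3-yl]oxy}diphenylsilane
Conditions: TBDPSCl, imidazole, DMF, rt
Reagents that add atoms: tert-butyl(chloro)diphenylsilane, CC(C)(C)[Si](Cl)(c1ccccc1)c1ccccc1
Why: standard imidazole-promoted silylation of a secondary alcohol, which does not touch the C4 stereocentre or the alkynylsilane.

Step 5
Reactants: 8 tert-butyl{[(3R)-6-methyl-1-(trimethylsilyl)hept-5-en-1-yn-3-yl]oxy}diphenylsilane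
Product: 9 {[(3R)-1-bromo-6-methylhept-5-en-1-yn-3-yl]oxy}(tert-butyl)diphenylsilane
Conditions: NBS (1.1 equiv), AgNO3 (10 mol %), dry acetone, 0 °C → rt, dark
Reagents that add atoms: N-bromosuccinimide, O=C1CCC(=O)N1Br
Why: silver-catalysed desilylative bromination of an alkynylsilane (silver acetylide, then bromine transfer) should give the 1-bromoalkyne directly, and without water or another nucleophile the trisubstituted alkene is not expected to be consumed.

Step 6
Reactants: 9 {[(3R)-1-bromo-6-methylhept-5-en-1-yn-3-yl]oxy}(tert-butyl)diphenylsilane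
Product: 10 {[(1Z,3R)-1-bromo-2-iodo-6-methylhepta-1,5-dien-3-yl]oxy}(tert-butyl)diphenylsilane
Conditions: LiI (2 equiv), Pd(OAc)2 (5 mol %), AcOH, rt
Reagents that add atoms: lithium iodide, [Li+].[I-]
Why: palladium-catalysed anti hydrohalogenation of a 1-haloalkyne, in which iodide adds to C3 (remote from bromine) trans to palladium on C2 and protodepalladation with retention leaves H trans to I, hence the Z isomer with Br and I cis.

Step 7
Reactants: 11 triethyl(vinyl)silane
Product: 13 (1-bromovinyl)triethylsilane, via dibromide 12 (not isolated)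
Conditions: Br2, CH2Cl2, −78 °C; then Et2NH, reflux
Reagents that add atoms: bromine, BrBr
Why: bromine addition to a vinylsilane followed by amine-induced dehydrobromination is the standard route to 1-bromovinylsilanes, the proton on the silicon- and bromine-bearing carbon being the one removed.

Step 8
Reactants: 10 {[(1Z,3R)-1-bromo-2-iodo-6-methylhepta-1,5-dien-3-yl]oxy}(tert-butyl)diphenylsilane; 13 (1-bromovinyl)triethylsilane
Product: 16 tert-butyl{[(1Z,3R)-1-bromo-6-methyl-2-[1-(triethylsilyl)ethenyl]hepta-1,5-dien-3-yl]oxy}diphenylsilane, via silylvinylmagnesium bromide 14 (not isolated), via silylvinylzinc chloride 15 (not isolated)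
Conditions: 13, Mg, THF, 40 °C; ZnCl2, THF, 0 °C; then 10, Pd(PPh3)4 (5 mol %), THF, rt
Reagents that add atoms: none
Why: Negishi coupling with retention of alkene geometry, oxidative addition being expected at the C–I bond well before the C–Br bond, so that the silylvinyl group takes the place of iodine cis to bromine.

Step 9
Reactants: 16 tert-butyl{[(1Z,3R)-1-bromo-6-methyl-2-[1-(triethylsilyl)ethenyl]hepta-1,5-dien-3-yl]oxy}diphenylsilane
Product: 17 tert-butyl{[(1R,3R,5S)-3-bromo-5-chloro-2-ethenylidene-4,4-dimethylcyclohexyl]oxy}diphenylsilane (C2–Br, C4–O and C6–Cl all cis)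
Conditions: Et2SCl·SbCl6 (1.1 equiv), MeNO2, −25 °C, 5 min; aq. NaHCO3/Na2SO3
Reagents that add atoms: chlorodiethylsulfonium hexachloroantimonate, CC[S+](Cl)CC.Cl[Sb-](Cl)(Cl)(Cl)(Cl)Cl
Why: Proposed new method: Cl+ is transferred from the chlorosulfonium salt to the trisubstituted C6=C1 alkene, the chloriranium ion is opened at tertiary C1 by C2 of the bromoalkene through a chair, the charge arrives at C3 (tertiary and β to silicon) and, with the twisted C7–Si bond aligned with the empty orbital, chloride-assisted loss of Et3Si+ leaves the C3=C7=C8 allene; the closest known reaction types are chlorosulfonium-induced cation–olefin cyclisations of prenyl-type alkenes and silane-terminated cation–olefin cyclisations. The single ring (C1–C6) closes in the 6-endo mode with respect to both the chloriranium ion and the C2=C3 bond. C6 is controlled by anti addition across C6=C1 (C–Cl antiperiplanar to the new C1–C2 bond and equatorial), C2 by the Z geometry of the bromoalkene (bromine trans to C4, hence equatorial), and both are related to C4 by the equatorial silyloxy group, which gives the all-cis 2,4,6 pattern. The step needs Cl+ to choose the prenyl alkene over the silyl diene, carbon and not the ether oxygen to open the ion, and C2 and not C3 to bond to C1; the higher substitution of C6=C1, the bulky and weakly basic TBDPS ether, and the six-membered ring together with the β-silyl stabilisation of the C3 cation are relied on for these.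

Step 10
Reactants: 17 tert-butyl{[(1R,3R,5S)-3-bromo-5-chloro-2-ethenylidene-4,4-dimethylcyclohexyl]oxy}diphenylsilane
Product: 18 (1R,3R,5S)-3-bromo-5-chloro-2-ethenylidene-4,4-dimethylcyclohexan-1-ol
Conditions: Bu4NF, AcOH (1:1), THF, 0 °C → rt
Reagents that add atoms: none
Why: fluoride-mediated silyl ether cleavage, buffered with acetic acid so that the secondary halides and the allene are not exposed to base, with no stereocentre touched.

Step 11
Reactants: 18 (1R,3R,5S)-3-bromo-5-chloro-2-ethenylidene-4,4-dimethylcyclohexan-1-ol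
Product: 19 (2S,4S,6S)-2-bromo-4,6-dichloro-3-ethenylidene-1,1-dimethylcyclohexane
Conditions: PPh3, Cl3CCOCCl3, CH2Cl2, 0 °C
Reagents that add atoms: hexachloroacetone, ClC(Cl)(Cl)C(=O)C(Cl)(Cl)Cl
Why: Appel-type chlorination in which chloride displaces the equatorial oxyphosphonium group at C4 by SN2 with inversion to give the axial chloride, the SN2' path through C7 being disfavoured because the equatorial C–O bond lies orthogonal to the C3=C7 π bond.

Step 12
Reactants: 19 (2S,4S,6S)-2-bromo-4,6-dichloro-3-ethenylidene-1,1-dimethylcyclohexane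
Product: 21 (2Z)-2-[(2S,4S,6S)-2-bromo-4,6-dichloro-3,3-dimethylcyclohexylidene]ethan-1-ol, via allylborane 20 (not isolated)
Conditions: Cy2BH (from BH3·SMe2 and cyclohexene), THF, −10 → 0 °C; then 30% H2O2, aq. NaOAc, 0 °C
Reagents that add atoms: hydrogen peroxide, OO
Why: hydroboration of a 1,1-disubstituted allene by a dialkylborane places boron on terminal C8 and hydrogen on central C7, the borane having to approach the C7=C8 bond in the plane of C2, C3 and C4 and expected to pass the equatorial hydrogen of C4 and not the equatorial bromine of C2, so that C8 turns towards C2 (Z) and cold oxidation of the allylborane with retention gives the allylic alcohol.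

Step 13
Reactants: 21 (2Z)-2-[(2S,4S,6S)-2-bromo-4,6-dichloro-3,3-dimethylcyclohexylidene]ethan-1-ol
Product: 22 (2S,3Z,4S,6S)-2-bromo-3-(2-bromoethylidene)-4,6-dichloro-1,1-dimethylcyclohexane
Conditions: PPh3, CBr4, CH2Cl2, 0 °C
Reagents that add atoms: carbon tetrabromide, BrC(Br)(Br)Br
Why: Appel bromination of a primary allylic alcohol should proceed by SN2 at C8 without allylic transposition and without touching the alkene geometry or the ring stereocentres.

**Compound list**

1 | 4-methylpent-3-enoic acid | CC(C)=CCC(O)=O | starting material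
2 | 1-(4-methylpent-3-enoyl)imidazole | CC(C)=CCC(=O)n1ccnc1 | intermediate (not isolated)
3 | N-methoxy-N,4-dimethylpent-3-enamide | CC(C)=CCC(=O)N(C)OC | intermediate
4 | ethynyltrimethylsilane | C#C[Si](C)(C)C | starting material
5 | lithium (trimethylsilyl)acetylide | [Li]C#C[Si](C)(C)C | intermediate (not isolated)
6 | 6-methyl-1-(trimethylsilyl)hept-5-en-1-yn-3-one | CC(C)=CCC(=O)C#C[Si](C)(C)C | intermediate
7 | (3R)-6-methyl-1-(trimethylsilyl)hept-5-en-1-yn-3-ol | C[Si](C)(C)C#C[C@H](O)CC=C(C)C | intermediate
8 | tert-butyl{[(3R)-6-methyl-1-(trimethylsilyl)hept-5-en-1-yn-3-yl]oxy}diphenylsilane | C[Si](C)(C)C#C[C@H](O[Si](c1ccccc1)(c1ccccc1)C(C)(C)C)CC=C(C)C | intermediate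
9 | {[(3R)-1-bromo-6-methylhept-5-en-1-yn-3-yl]oxy}(tert-butyl)diphenylsilane | BrC#C[C@H](O[Si](c1ccccc1)(c1ccccc1)C(C)(C)C)CC=C(C)C | intermediate
10 | {[(1Z,3R)-1-bromo-2-iodo-6-methylhepta-1,5-dien-3-yl]oxy}(tert-butyl)diphenylsilane (Br and I cis) | Br/C=C(\I)[C@H](O[Si](c1ccccc1)(c1ccccc1)C(C)(C)C)CC=C(C)C | intermediate
11 | triethyl(vinyl)silane | C=C[Si](CC)(CC)CC | starting material
12 | (1,2-dibromoethyl)triethylsilane (racemic) | CC[Si](CC)(CC)C(Br)CBr | intermediate (not isolated)
13 | (1-bromovinyl)triethylsilane | C=C(Br)[Si](CC)(CC)CC | intermediate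
14 | bromo[1-(triethylsilyl)vinyl]magnesium | Br[Mg]C(=C)[Si](CC)(CC)CC | intermediate (not isolated)
15 | chloro[1-(triethylsilyl)vinyl]zinc | Cl[Zn]C(=C)[Si](CC)(CC)CC | intermediate (not isolated)
16 | tert-butyl{[(1Z,3R)-1-bromo-6-methyl-2-[1-(triethylsilyl)ethenyl]hepta-1,5-dien-3-yl]oxy}diphenylsilane, the TBDPS ether of (1Z)-1-bromo-2-[(1R)-1-hydroxy-4-methylpent-3-enyl]-3-(triethylsilyl)buta-1,3-diene (Br cis to the silylvinyl group) | Br/C=C(\C(=C)[Si](CC)(CC)CC)[C@H](O[Si](c1ccccc1)(c1ccccc1)C(C)(C)C)CC=C(C)C | intermediate (key-step precursor)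
17 | tert-butyl{[(1R,3R,5S)-3-bromo-5-chloro-2-ethenylidene-4,4-dimethylcyclohexyl]oxy}diphenylsilane (all-cis) | CC1(C)[C@H](Br)C(=C=C)[C@H](O[Si](c2ccccc2)(c2ccccc2)C(C)(C)C)C[C@@H]1Cl | intermediate (key-step product)
18 | (1R,3R,5S)-3-bromo-5-chloro-2-ethenylidene-4,4-dimethylcyclohexan-1-ol | CC1(C)[C@H](Br)C(=C=C)[C@H](O)C[C@@H]1Cl | intermediate
19 | (2S,4S,6S)-2-bromo-4,6-dichloro-3-ethenylidene-1,1-dimethylcyclohexane | CC1(C)[C@H](Br)C(=C=C)[C@@H](Cl)C[C@@H]1Cl | intermediate
20 | {(2Z)-2-[(2S,4S,6S)-2-bromo-4,6-dichloro-3,3-dimethylcyclohexylidene]ethyl}dicyclohexylborane | CC1(C)[C@H](Br)/C(=C\CB(C2CCCCC2)C2CCCCC2)[C@@H](Cl)C[C@@H]1Cl | intermediate (not isolated)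
21 | (2Z)-2-[(2S,4S,6S)-2-bromo-4,6-dichloro-3,3-dimethylcyclohexylidene]ethan-1-ol | CC1(C)[C@H](Br)/C(=C\CO)[C@@H](Cl)C[C@@H]1Cl | intermediate
22 | (2S,3Z,4S,6S)-2-bromo-3-(2-bromoethylidene)-4,6-dichloro-1,1-dimethylcyclohexane | CC1(C)[C@H](Br)/C(=C\CBr)[C@@H](Cl)C[C@@H]1Cl | target

**Step count.** Total: 13 steps. Longest linear sequence: 12 steps (steps 1–6 and 8–13; step 7 is a one-step side branch).

**Steps most likely to fail**

1. Step 9 (proposed new method). The chloriranium ion may be opened by the ether oxygen, or not at all by the weakly nucleophilic bromoalkene. Bond formation may go through C3 to a five-membered ring. A hydride may shift from C4 to the C3 cation before silicon leaves. The chair may carry the silyloxy group axial, which would give the wrong relative configuration. Fallback with known chemistry, bromine being introduced after ring closure: it sets out from 8 and comes back at 22. K2CO3 in MeOH removes the alkynyl silicon to give the terminal alkyne tert-butyl{[(3R)-6-methylhept-5-en-1-yn-3-yl]oxy}diphenylsilane F1. Enyne cross-metathesis with ethylene (1 atm, second-generation Grubbs catalyst RuCl2(H2IMes)(PCy3)(=CHPh), CH2Cl2, rt) gives the 2-substituted butadiene tert-butyl{[(4R)-7-methyl-3-methylideneocta-1,6-dien-4-yl]oxy}diphenylsilane F2. Et2SCl·SbCl6 (MeNO2, −25 °C) then meets a 1,1-disubstituted alkene that attacks through its CH2 terminus, the ordinary nucleophile of halonium-induced polyene cyclisation, and loss of the C2 proton from the allyl cation gives the vinylcyclohexene tert-butyl{[(1R,5S)-5-chloro-2-ethenyl-4,4-dimethylcyclohex-2-en-1-yl]oxy}diphenylsilane F3. Bu4NF/AcOH gives the alcohol (1R,5S)-5-chloro-2-ethenyl-4,4-dimethylcyclohex-2-en-1-ol F4. PPh3/Cl3CCOCCl3 gives the inverted chloride (4S,6S)-4,6-dichloro-1-ethenyl-3,3-dimethylcyclohex-1-ene F5. 1,4-Addition of Br2 (CH2Cl2, −78 °C) across the C2=C3–C7=C8 diene places bromine on C2 and C8 and reaches 22. This path gives up control of C2 and of the alkene geometry, so isomers would have to be separated.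

2. Step 12. The borane may approach from the C2 side (poor facial selectivity). A 1,3-boron shift may scramble the alkene geometry. The axial C4 chloride may be lost by vinylogous elimination from the allylborane before or during oxidation. Fallback: it sets out from 19 and comes back at 21. The uncatalysed dialkylborane addition is replaced by a platinum-catalysed hydroboration with pinacolborane (Pt(dba)2, P(t-Bu)3, toluene, 50 °C), which also puts boron on the terminal carbon of 1,1-disubstituted allenes. It gives the isolable allylboronate 2-{(2Z)-2-[(2S,4S,6S)-2-bromo-4,6-dichloro-3,3-dimethylcyclohexylidene]ethyl}-4,4,5,5-tetramethyl-1,3,2-dioxaborolane F6. As a weakly Lewis-acidic boronic ester it should neither undergo the boron shift nor eliminate, its geometry can be checked before use, and NaBO3·4H2O (THF/H2O, 0 °C) then oxidises it to 21.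

3. Step 6. Iodide may add with poor regiocontrol, halogen may be exchanged at the bromoalkyne terminus, or palladium may turn over slowly in the presence of iodide. Fallback: it sets out from 8 and comes back at 16, and it also removes the C–I against C–Br selectivity that step 8 needs. The terminal alkyne tert-butyl{[(3R)-6-methylhept-5-en-1-yn-3-yl]oxy}diphenylsilane F1 (K2CO3, MeOH, as above) undergoes syn silylstannation with Me3SiSnBu3 (Pd(PPh3)4, THF, 65 °C), tin going to the internal carbon, to give tert-butyl{[(1Z,3R)-6-methyl-2-(tributylstannyl)-1-(trimethylsilyl)hepta-1,5-dien-3-yl]oxy}diphenylsilane F7. I2 (CH2Cl2, 0 °C) cleaves only the C–Sn bond with retention to give tert-butyl{[(1Z,3R)-2-iodo-6-methyl-1-(trimethylsilyl)hepta-1,5-dien-3-yl]oxy}diphenylsilane F8. Negishi coupling with 15 under the conditions of step 8 gives tert-butyl{[(1Z,3R)-6-methyl-2-[1-(triethylsilyl)ethenyl]-1-(trimethylsilyl)hepta-1,5-dien-3-yl]oxy}diphenylsilane F9. Ipso-bromodesilylation of the trimethylsilyl group with NBS (MeCN, 0 °C), with retention, gives 16.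

**Further compounds**

F1 | step 9 | tert-butyl{[(3R)-6-methylhept-5-en-1-yn-3-yl]oxy}diphenylsilane | C#C[C@H](O[Si](c1ccccc1)(c1ccccc1)C(C)(C)C)CC=C(C)C
F2 | step 9 | tert-butyl{[(4R)-7-methyl-3-methylideneocta-1,6-dien-4-yl]oxy}diphenylsilane | C=CC(=C)[C@H](O[Si](c1ccccc1)(c1ccccc1)C(C)(C)C)CC=C(C)C
F3 | step 9 | tert-butyl{[(1R,5S)-5-chloro-2-ethenyl-4,4-dimethylcyclohex-2-en-1-yl]oxy}diphenylsilane | CC1(C)C=C(C=C)[C@H](O[Si](c2ccccc2)(c2ccccc2)C(C)(C)C)C[C@@H]1Cl
F4 | step 9 | (1R,5S)-5-chloro-2-ethenyl-4,4-dimethylcyclohex-2-en-1-ol | CC1(C)C=C(C=C)[C@H](O)C[C@@H]1Cl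
F5 | step 9 | (4S,6S)-4,6-dichloro-1-ethenyl-3,3-dimethylcyclohex-1-ene | CC1(C)C=C(C=C)[C@@H](Cl)C[C@@H]1Cl
F6 | step 12 | 2-{(2Z)-2-[(2S,4S,6S)-2-bromo-4,6-dichloro-3,3-dimethylcyclohexylidene]ethyl}-4,4,5,5-tetramethyl-1,3,2-dioxaborolane | CC1(C)[C@H](Br)/C(=C\CB2OC(C)(C)C(C)(C)O2)[C@@H](Cl)C[C@@H]1Cl
F7 | step 6 | tert-butyl{[(1Z,3R)-6-methyl-2-(tributylstannyl)-1-(trimethylsilyl)hepta-1,5-dien-3-yl]oxy}diphenylsilane | C[Si](C)(C)/C=C(\[Sn](CCCC)(CCCC)CCCC)[C@H](O[Si](c1ccccc1)(c1ccccc1)C(C)(C)C)CC=C(C)C
F8 | step 6 | tert-butyl{[(1Z,3R)-2-iodo-6-methyl-1-(trimethylsilyl)hepta-1,5-dien-3-yl]oxy}diphenylsilane | C[Si](C)(C)/C=C(\I)[C@H](O[Si](c1ccccc1)(c1ccccc1)C(C)(C)C)CC=C(C)C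
F9 | step 6 | tert-butyl{[(1Z,3R)-6-methyl-2-[1-(triethylsilyl)ethenyl]-1-(trimethylsilyl)hepta-1,5-dien-3-yl]oxy}diphenylsilane | C[Si](C)(C)/C=C(\C(=C)[Si](CC)(CC)CC)[C@H](O[Si](c1ccccc1)(c1ccccc1)C(C)(C)C)CC=C(C)C
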